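**Retrosynthetic overview**

- Numbering: tetralone C1 (C=O), C4 (stereocentre), C4a, C5–C8, C8a; naphthalene C1' (bonded to C4), C4' (OH), C4a', C8' (OMe), C8a'. The strategy rests on ring C (C1'–C4', C4a', C8a'): its OH at C4' lies para to the C1'–C4 bond and the OMe at C8' lies peri to C1', which is the pattern an acid-opened 1-substituted 1,4-epoxy-1,4-dihydronaphthalene from 3-methoxybenzyne leaves behind.
- Target 16 ⇐ BCl3 cleavage of the two ring A isopropyl ethers of 15 ⇐ acid opening of the oxygen bridge of 13 with ketal hydrolysis. Ring A is carried as isopropyl rather than methyl ethers, because the C8' methyl ether must survive its unmasking.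
- 13 ⇐ [4+2] cycloaddition of 3-methoxybenzyne (from 11) across the 2-furyl group on C4 of 10, forming C1'–C8a' and C4'–C4a' and closing ring C as its 1,4-epoxide.
- 10 ⇐ iridium-catalysed asymmetric hydrogenation of the 4-furyl-1,2-dihydronaphthalene 9 (sets C4) ⇐ 2-furyllithium addition to the 4-oxo ketal 5 and dehydration ⇐ benzylic oxidation of ketal 4 ⇐ 5,8-dimethoxy-1-tetralone 1 after methyl-to-isopropyl exchange.
- Ring order: rings A and B are bought as the tetralone; the furan is attached at C4; ring C closes in the cycloaddition, ring D arriving with the aryne; ring C becomes aromatic in the acid step.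

Key step: step 8

Assumption: the (S)-phosphinooxazoline ligand is taken to deliver hydrogen to the alkene face that gives (S)-C4 in 10; if the first run shows the opposite sense, the (R)-ligand is used and nothing else changes.

Remark on descriptors: C4 is (S) in 10 and 13 and (R) in 14, 15 and 16 with the same arrangement in space, because the C4 substituent that becomes the naphthalene no longer carries an oxygen on its attached carbon and drops below C4a in CIP rank.

**Route**

Step 1
Reactants: 1 5,8-dimethoxy-3,4-dihydronaphthalen-1(2H)-one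
Product: 2 5,8-dihydroxy-3,4-dihydronaphthalen-1(2H)-one
Conditions: BBr3 (3 equiv), CH2Cl2, −78 °C → rt; then H2O
Reagents that add atoms: none
Why: Lewis-acid cleavage of aryl methyl ethers (BBr3 demethylation) frees both ring A phenols so that they can be re-protected with a group removable beside the later C8' methyl ether.

Step 2
Reactants: 2 5,8-dihydroxy-3,4-dihydronaphthalen-1(2H)-one
Product: 3 5,8-diisopropoxy-3,4-dihydronaphthalen-1(2H)-one
Conditions: 2-bromopropane (4 equiv), K2CO3, DMF, 60 °C, under N2
Reagents that add atoms: 2-bromopropane, CC(C)Br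
Why: Williamson ether synthesis; both phenols, including the hydrogen-bonded C8 hydroxyl, should alkylate under forcing carbonate conditions, and isopropyl ethers are chosen because BCl3 removes them later beside an aryl methyl ether.

Step 3
Reactants: 3 5,8-diisopropoxy-3,4-dihydronaphthalen-1(2H)-one
Product: 4 5,8-diisopropoxy-1-tetralone ethylene ketal (spiro-1,3-dioxolane at C1)
Conditions: HOCH2CH2OH (5 equiv), p-TsOH·H2O (cat.), benzene, reflux, Dean–Stark trap
Reagents that add atoms: ethylene glycol, OCCO
Why: Acid-catalysed ketalisation driven by azeotropic removal of water masks C1 so that C4 can be oxidised and then attacked by an organolithium; aryl isopropyl ethers tolerate the sulfonic acid.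

Step 4
Reactants: 4 5,8-diisopropoxy-1-tetralone ethylene ketal
Product: 5 5,8-diisopropoxytetralin-1,4-dione mono(ethylene ketal) (ketone at C4, dioxolane at C1)
Conditions: t-BuOOH (70% aq., 6 equiv), Rh2(cap)4 (1 mol %; cap = caprolactamate), NaHCO3, ClCH2CH2Cl, 40 °C
Reagents that add atoms: tert-butyl hydroperoxide, CC(C)(C)OO
Why: Benzylic C–H oxidation by tert-butylperoxyl radicals under dirhodium caprolactamate catalysis should convert the only benzylic CH2 (C4, activated by the dialkoxyarene) into the ketone, and the hydrogencarbonate buffer should keep the dioxolane intact.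

Step 5
Reactants: 5 5,8-diisopropoxytetralin-1,4-dione mono(ethylene ketal); 6 furan
Product: 8 4-(furan-2-yl)-4-hydroxy-5,8-diisopropoxy-1-tetralone ethylene ketal (racemic tertiary alcohol), via 2-furyllithium 7 (not isolated)
Conditions: 6 (1.5 equiv), n-BuLi, THF, −78 → 0 °C; then 5, −78 °C; aq. NH4Cl
Reagents that add atoms: none
Why: α-Lithiation of furan and 1,2-addition of the aryllithium to the aryl ketone; the new centre is racemic and is removed again in step 6.

Step 6
Reactants: 8 4-(furan-2-yl)-4-hydroxy-5,8-diisopropoxy-1-tetralone ethylene ketal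
Product: 9 4-(furan-2-yl)-5,8-diisopropoxy-1,2-dihydronaphthalene 1-ethylene ketal (C3=C4 alkene)
Conditions: MsCl, Et3N (excess), DMAP (cat.), CH2Cl2, 0 °C → rt; chromatography on Et3N-washed silica
Reagents that add atoms: none
Why: Dehydration through the tertiary mesylate (sulfene mesylation, then E1/E2 elimination) can place the double bond only at C3=C4 because C3 bears the only β-hydrogens, and the basic medium avoids acid-triggered loss of the ketal with aromatisation to a naphthyl ether.

Step 7
Reactants: 9 4-(furan-2-yl)-5,8-diisopropoxy-1,2-dihydronaphthalene 1-ethylene ketal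
Product: 10 (S)-4-(furan-2-yl)-5,8-diisopropoxy-1-tetralone ethylene ketal
Conditions: H2 (50 bar), [Ir(cod)(L)]BArF (2 mol %; L = (S)-4-tert-butyl-2-[2-(diphenylphosphanyl)phenyl]-4,5-dihydrooxazole, BArF = B[3,5-(CF3)2C6H3]4), K3PO4 (powder), CH2Cl2, rt
Reagents that add atoms: none
Why: Asymmetric hydrogenation of an unfunctionalised trisubstituted aryl alkene with a cationic iridium N,P catalyst (1-aryl-3,4-dihydronaphthalene class): the chiral ligand selects the alkene face and so sets C4, the furan needs harsher conditions to be reduced, and solid K3PO4 takes up acid released by the iridium hydrides.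

Step 8
Reactants: 10 (S)-4-(furan-2-yl)-5,8-diisopropoxy-1-tetralone ethylene ketal; 11 3-methoxy-2-(trimethylsilyl)phenyl trifluoromethanesulfonate
Product: 13 8'-methoxy-1',4'-epoxy-1',4'-dihydronaphthalene adduct carrying the (S)-tetralin-4-yl ketal on the C1' bridgehead (both bridgehead diastereomers), via 3-methoxybenzyne 12 (not isolated)
Conditions: 11 (2.5 equiv, slow addition), CsF (5 equiv), MeCN, rt
Reagents that add atoms: none
Why: Fluoride attacks silicon of 11 and triflate leaves, giving 3-methoxybenzyne 12, which adds across furan C2/C5 of 10 in a concerted, asynchronous [4+2] cycloaddition (aryne–furan Diels–Alder; the closest known cases are cycloadditions of 3-alkoxybenzynes with 2-alkylfurans). Ring C (C1'–C4', C4a', C8a') closes by this cycloaddition in its 1,4-oxygen-bridged form, the two new bonds being C1'–C8a' and C4'–C4a'. The bridgehead centres C1' and C4' are tied to each other by the bridge; their sense relative to C4 is not controlled and need not be, since step 9 removes both, and C4 is not touched. The selectivity needed is regiochemical: the methoxy group distorts the aryne so that the carbon meta to it is the more electrophilic, the unsubstituted furan C5 should bond to it first, and the tetralinyl-bearing furan carbon is left to bond next to OMe, which gives the C8'-OMe/C1' peri pattern. Some of the other regioisomer is expected and is removed by chromatography here or at 15. The furan is by far the best aryne trap in 10; the dialkoxyarene, ketal and ethers should be inert to CsF and to the aryne.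

Step 9
Reactants: 13 8'-methoxy-1',4'-epoxy-1',4'-dihydronaphthalene adduct
Product: 15 (R)-4-(4-hydroxy-8-methoxynaphthalen-1-yl)-5,8-diisopropoxy-3,4-dihydronaphthalen-1(2H)-one, via naphthol ketal 14 (not isolated)
Conditions: 2 M HCl (aq.), THF, rt
Reagents that add atoms: water, O
Why: Acid-catalysed isomerisation of a 1,4-epoxy-1,4-dihydronaphthalene to a 1-naphthol: the tertiary benzylic C1'–O bond, helped by the ortho C8' methoxy group, ionises and loss of the C4' proton aromatises ring C with OH at C4', so both bridgehead diastereomers converge; the same acid hydrolyses the dioxolane while the isopropyl ethers and C4 stay untouched.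

Step 10
Reactants: 15 (R)-4-(4-hydroxy-8-methoxynaphthalen-1-yl)-5,8-diisopropoxy-3,4-dihydronaphthalen-1(2H)-one
Product: 16 (R)-5,8-dihydroxy-4-(4-hydroxy-8-methoxynaphthalen-1-yl)-3,4-dihydronaphthalen-1(2H)-one (target)
Conditions: BCl3 (1 M in CH2Cl2, 6 equiv), CH2Cl2, −78 → 0 °C; then H2O
Reagents that add atoms: none
Why: Lewis-acid dealkylation of aryl ethers: BCl3 cleaves secondary isopropyl aryl ethers (the C8 one helped by chelation to the ketone) far faster than an unchelated aryl methyl ether, so the C8' methoxy group should remain and C4 is not affected.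

**Compound list**

1 | 5,8-dimethoxy-3,4-dihydronaphthalen-1(2H)-one | COc1ccc(OC)c2c1CCCC2=O | starting material
2 | 5,8-dihydroxy-3,4-dihydronaphthalen-1(2H)-one | O=C1CCCc2c(O)ccc(O)c12 | intermediate
3 | 5,8-diisopropoxy-3,4-dihydronaphthalen-1(2H)-one | O=C1CCCc2c(OC(C)C)ccc(OC(C)C)c12 | intermediate
4 | 5,8-diisopropoxy-1-tetralone ethylene ketal | C1CCC2(OCCO2)c2c(OC(C)C)ccc(OC(C)C)c12 | intermediate
5 | 5,8-diisopropoxytetralin-1,4-dione mono(ethylene ketal) | O=C1CCC2(OCCO2)c2c(OC(C)C)ccc(OC(C)C)c12 | intermediate
6 | furan | c1ccoc1 | starting material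
7 | 2-furyllithium (not isolated) | [Li]c1ccco1 | intermediate
8 | 4-(furan-2-yl)-4-hydroxy-5,8-diisopropoxy-1-tetralone ethylene ketal (racemic) | OC1(c2ccco2)CCC2(OCCO2)c2c(OC(C)C)ccc(OC(C)C)c12 | intermediate
9 | 4-(furan-2-yl)-5,8-diisopropoxy-1,2-dihydronaphthalene 1-ethylene ketal | c1ccoc1C1=CCC2(OCCO2)c2c(OC(C)C)ccc(OC(C)C)c12 | intermediate
10 | (S)-4-(furan-2-yl)-5,8-diisopropoxy-1-tetralone ethylene ketal | c1ccoc1[C@H]1CCC2(OCCO2)c2c(OC(C)C)ccc(OC(C)C)c12 | intermediate
11 | 3-methoxy-2-(trimethylsilyl)phenyl trifluoromethanesulfonate | COc1cccc(OS(=O)(=O)C(F)(F)F)c1[Si](C)(C)C | starting material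
12 | 3-methoxybenzyne (not isolated) | COC1=CC=CC#C1 | intermediate
13 | 8'-methoxy-1',4'-epoxy-1',4'-dihydronaphthalene adduct, C1' bearing the (S)-tetralin-4-yl ketal, both bridgehead diastereomers (bridgeheads left unassigned) | COc1cccc2C3OC(C=C3)([C@H]3CCC4(OCCO4)c4c(OC(C)C)ccc(OC(C)C)c34)c12 | intermediate
14 | (R)-4-(4-hydroxy-8-methoxynaphthalen-1-yl)-5,8-diisopropoxy-1-tetralone ethylene ketal (not isolated) | COc1cccc2c(O)ccc([C@H]3CCC4(OCCO4)c4c(OC(C)C)ccc(OC(C)C)c43)c12 | intermediate
15 | (R)-4-(4-hydroxy-8-methoxynaphthalen-1-yl)-5,8-diisopropoxy-3,4-dihydronaphthalen-1(2H)-one | COc1cccc2c(O)ccc([C@H]3CCC(=O)c4c(OC(C)C)ccc(OC(C)C)c43)c12 | intermediate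
16 | (R)-5,8-dihydroxy-4-(4-hydroxy-8-methoxynaphthalen-1-yl)-3,4-dihydronaphthalen-1(2H)-one | COc1cccc2c(O)ccc([C@H]3CCC(=O)c4c(O)ccc(O)c43)c12 | target

Total step count: 10. Longest linear sequence: 10 steps (1 → 16).

**Steps most likely to fail**

1. Step 8. The regiochemical preference may be weak because the tetralinyl group is bulky, and two regioisomers, each as two bridgehead diastereomers, may be hard to separate. The fallback puts a trimethylsilyl group on furan C5 to make that terminus both the ipso-activated and the more hindered one; it sets out from ketone 5 and returns at 15. Commercial 2-(trimethylsilyl)furan is lithiated at C5 with n-BuLi in THF to 5-(trimethylsilyl)furan-2-yllithium F1, which is added to 5 to give the silylated tertiary alcohol F2. MsCl/Et3N dehydration as in step 6 should give the silylated alkene F3, and the hydrogenation of step 7 the (S)-5-silylfuran ketal F4. With 11 and CsF in MeCN, F4 should give the C4'-silylated cycloadduct F5, since attack at the silicon-bearing carbon (β-silicon stabilisation) and the bulk of SiMe3 should both steer that terminus to the aryne carbon remote from OMe. Aqueous HCl in THF then ionises C1'–O as in step 9; the C4' silyl group leaves in place of the proton (β-silyl elimination from the allyl cation), the ketal is hydrolysed, and the route is rejoined at 15.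

2. Step 7. Facial discrimination may be poor for an alkene flanked by the furyl group and the peri isopropoxy group, and acid released by the iridium hydrides may open the ketal and aromatise ring B. The fallback replaces asymmetric catalysis by resolution; it sets out from 9 and returns at 10. Alkene 9 is hydrogenated under non-acidic heterogeneous conditions (H2, 1–3 bar, Pd/C, EtOAc with 1% Et3N) to the racemic furan ketal F6. Preparative chromatography on a polysaccharide chiral stationary phase (supercritical CO2/alcohol) then delivers the (S)-enantiomer 10.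

3. Step 4. The radical oxidation may stall at the benzylic alcohol or peroxide, attack an isopropyl methine, or cost the ketal. The fallback builds the same mono-ketal by oxidative dearomatisation; it sets out from 3 and returns at 5. Tetralone 3 is dehydrogenated (Pd(O2CCF3)2, 2-(dimethylamino)pyridine, p-TsOH, O2, DMSO, 80 °C) to 5,8-diisopropoxynaphthalen-1-ol F7. Oxidation with PhI(OAc)2 (2.2 equiv) in ethylene glycol/MeCN at 0 °C gives the para-quinone mono(ethylene ketal) F8. Hydrogenation of its C2=C3 bond (H2, 1 atm, Pd/C, EtOAc, K2CO3) gives 5; ring A is symmetrically substituted, so the ketone/ketal assignment is the same as in the main route.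

**Further compounds**

F1 | step 8 | 5-(trimethylsilyl)furan-2-yllithium | C[Si](C)(C)c1ccc([Li])o1
F2 | step 8 | 4-hydroxy-5,8-diisopropoxy-4-[5-(trimethylsilyl)furan-2-yl]-1-tetralone ethylene ketal (racemic) | C[Si](C)(C)c1ccc(o1)C1(O)CCC2(OCCO2)c2c(OC(C)C)ccc(OC(C)C)c12
F3 | step 8 | 5,8-diisopropoxy-4-[5-(trimethylsilyl)furan-2-yl]-1,2-dihydronaphthalene 1-ethylene ketal | C[Si](C)(C)c1ccc(o1)C1=CCC2(OCCO2)c2c(OC(C)C)ccc(OC(C)C)c12
F4 | step 8 | (S)-5,8-diisopropoxy-4-[5-(trimethylsilyl)furan-2-yl]-1-tetralone ethylene ketal | C[Si](C)(C)c1ccc(o1)[C@H]1CCC2(OCCO2)c2c(OC(C)C)ccc(OC(C)C)c12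
F5 | step 8 | 8'-methoxy-4'-(trimethylsilyl)-1',4'-epoxy-1',4'-dihydronaphthalene adduct, C1' bearing the (S)-tetralin-4-yl ketal (bridgeheads unassigned) | COc1cccc2C3([Si](C)(C)C)OC(C=C3)([C@H]3CCC4(OCCO4)c4c(OC(C)C)ccc(OC(C)C)c34)c12
F6 | step 7 | racemic 4-(furan-2-yl)-5,8-diisopropoxy-1-tetralone ethylene ketal | c1ccoc1C1CCC2(OCCO2)c2c(OC(C)C)ccc(OC(C)C)c12
F7 | step 4 | 5,8-diisopropoxynaphthalen-1-ol | Oc1cccc2c(OC(C)C)ccc(OC(C)C)c12
F8 | step 4 | 5,8-diisopropoxynaphthalene-1,4-dione 4-mono(ethylene ketal) | O=C1C=CC2(OCCO2)c2c(OC(C)C)ccc(OC(C)C)c12
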